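I started from the easy step, one coupling of one nucleophile with one electrophile, and kept books on the acid it leaves.

    electrophile + nucleophile → acid set free + target (k1 = 1.6 /M/min)
    nucleophile + acid set free ⇌ protonated nucleophile, settled at all times (K2 = 1300 /M)
    acid set free + free base ⇌ salt of the base (K3 = 3500 /M, k3 = 8.8 /M/min)
    target → over-reaction product (k4 = 1.8 /min)
    nucleophile + protic impurity → quenched reagent (k5 = 0.28 /M/min)
    electrophile + target → side product (k6 = 1.1 /M/min)

| setting | Thursday's | Monday's |
|---|---|---|
| electrophile | 0.50 M | 0.50 M |
| free base | 2.20 equiv | 1.10 equiv |
| protonated nucleophile | 0.900 equiv | 0.900 equiv |
| protic impurity | 0.500 M | 0.500 M |
| time | 20 min | 20 min |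

1. part of the electrophile that has reacted at the end, Thursday's
2. part of the electrophile that has reacted at the end, Monday's
3. what raising the equivalents of free base from its lowest to its highest value here does to the part of the electrophile that has reacted (changes below 5 percentage points count as none) (no change / it falls / it rises)

- a species is counted by the electrophile in it: one side product counts as two
- run time (Thursday's): 20 min

1. The nucleophile was charged protonated, so each one entered the flask carrying one acid.

2. Coupling it set free a second acid, so a coupling put two acids on the bill of the free base.

3. A quenched nucleophile left only the acid it carried, so it cost one. At the charges, coupling outran quenching 5.71 to one, so I booked every nucleophile at two and kept quenching as a slight relief.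

4. The full bill was therefore 1.80 equiv of free base.

5. I named the cover: the equivalents of free base charged, divided by that bill. The zero of my scale was a cover of one, where base and nucleophile close their books together.

6. Monday's flask had a cover of 0.611, so I took its free base as the limiting reagent. Its free base should fall faster, as a part of its charge, than its protonated nucleophile.

7. Thursday's flask had a cover of 1.22, so I expected the opposite order there, and I expected more electrophile to react there than in Monday's flask.

My ledger had no clock, so I gave no percentages, just a direction.

The forecast gave 67% for Thursday's and 50% for Monday's, and said of the trend: it rises. Its ground was that “each coupling produces more acid that locks up more nucleophile”. We agreed on the direction; the forecast named percentages and I did not.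

The simulation gave 64.8% for Thursday's and 49.9% for Monday's. With the free base raised from Monday's charge to Thursday's, the part of the electrophile that had reacted changed as follows: it rises, by 15 percentage points.

In Monday's flask the free base had a half-life of 5.8 min at the end, by the forward step alone, shorter than the run of 20 min. At that time 14.8% of its charge stood, against 39.9% of the protonated nucleophile, while Thursday's flask held 41.4% against 17.8%. A neighbour flask, Monday's with 0.540 equiv of protonated nucleophile, has a cover of 1.02, and at the end it held 31.1% of its free base against 20.5% of its protonated nucleophile.

The constants are invented; what happens was integrated by code.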